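The north and west runs differ in charge, so you can read them as two sets of books on the limiting reagent, the starting material.

| flask | starting material | remark | time |
|---|---|---|---|
| north | 0.20 M | run made earlier |  |
| west | 0.80 M | run made earlier |  |
| flask | 0.40 M |  | 4.0 h |

- north (time / h: target / %, isomer of the product / %): 0.417: 19.6, 9.4; 0.667: 27.1, 12.9; 1.33: 40.3, 19.7; 2.50: 50.0, 24.7; 5.00: 59.0, 25.0
- west (time / h: target / %, isomer of the product / %): 1.00: 30.2, 13.1; 2.00: 37.6, 18.8; 3.00: 42.9, 20.8; 4.00: 45.2, 19.4; 5.00: 47.8, 20.3

(scatter of a reading: 0.5 percentage points)

- a species is counted by the starting material in it: one idle adduct or homo dimer counts as two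
- amounts and yields of target count crystals and idle adduct too
- given per volume of solution although it is solid: crystals
- steps thought possible: starting material <-> isomer of the product; starting material <-> target; 2 starting material -> homo dimer; starting material + target <-> idle adduct; crystals <-> target
- in an amount of target, one idle adduct counts as one target

* share of target in target plus isomer of the product at 1.0 min
* share of target in target plus isomer of the product at 4.0 h
* which of target and isomer of the product there is more of at 4.0 h

At the last readings, north books 59.0% as target and 25.0% as isomer of the product. West books 47.8% and 20.3%. Crystals and idle adduct stand inside the target entry. The gap g, the percentage in neither entry, holds starting material, homo dimer and the other half of any idle adduct: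

north: g = 16.0%
west: g = 31.9%

North gives 70.2% and west 70.2% for the selectivity S, the share of target in target plus isomer of the product. Across a factor of 4.00 in charge, the gap grew to twice the north value while S stayed level. So you book the gap first and split the remainder by S.

My reckoning for the flask takes the middle gap, because 0.40 M is the geometric middle of the two charges. These readings come from later than 4.0 h, so the entry is rough:

gap: 24.0%
remainder: 76.0%
target, S of that: 53.4%
isomer of the product, the rest: 22.6%

For 1.0 min I take the share at the earliest north reading, made at 0.417 h: 67.6%.

The forecast, reasoning from “two parallel first-order routes”, gives 67.5% at 1.0 min, 69.5% at 4.0 h and target ahead. Its share at 4.0 h lies below my S.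

The flask gives 70.6% at 1.0 min and 69.7% at 4.0 h, with target ahead, 52.1% against 22.7%.

    starting material ⇌ isomer of the product (K = 2.90, k = 7.90 × 10⁻⁵ /s)
    starting material ⇌ target (K = 0.920, k = 1.90 × 10⁻⁴ /s)
    2 starting material → homo dimer (k = 1.40 × 10⁻⁴ /M/s)
    starting material + target ⇌ idle adduct, settled at all times (K = 1.10 /M)
    crystals ⇌ target, rate k5*(cs5 - [target]) while solid is left; crystals form when [target] > cs5 (solubility = 4.30 mM, k = 6.20 × 10⁻⁴ /s)

At 4.0 h the flask's gap stands at 25.2%, and S on its remainder gives 52.5% target. The neighbour flask, charged at 0.16 M, has a gap of 17.6% at 4.0 h, holding 8.59% starting material and 8.96% homo dimer. The flask holds twice that homo dimer, 18.6%. S on the neighbour's remainder gives 57.8% target and 24.6% isomer of the product. The neighbour stands at 56.4% and 26.0%, a share of 68.5%.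

The earlier runs and the new flask are calculated from invented constants, noise included.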